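**Retrosynthetic overview**

- Feature: in the chroman-4-one (rings A and C), C2 is a CH2 bonded to O1 and to the stereogenic C3, and C5 carries OMe. O1–C2 and the 5-OMe are therefore traced back to the two rotationally equivalent methoxy groups of a 2,6-dimethoxyaryl ketone.
- Last C–C disconnection: C2–C3, made by enantioselective carbene C–H insertion from a C3 diazo ketone into one OCH3 group. This closes pyranone ring C last and sets C3.
- The diazo ketone comes from diazo transfer to a deoxybenzoin, itself made by palladium-catalysed α-arylation (C3–C1' bond) of the ring A acetophenone with the ring B bromochromene.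
- Ring A piece: 3,5-dimethoxyphenol, silylated, lithiated between the methoxy groups and acetylated. Ring B piece: 5-bromosalicylaldehyde, via propargyl ether, Baeyer–Villiger oxidation and a Claisen cascade.
- Ring order: the 2H-pyran ring of the chromene first (step 4), pyranone ring C second (step 9). Both phenols travel as triisopropylsilyl (TIPS) ethers and are freed in the last step.

Key step: step 9

Assumption: the sense of induction of the phthalimido-tert-leucinate dirhodium catalyst on this substrate cannot be predicted with certainty. The route is written for whichever ligand antipode an analytical run shows to be the one giving the 3S product.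

**Route**

Step 1
Reactants: 1 5-bromo-2-hydroxybenzaldehyde; 2 3-chloro-3-methylbut-1-yne
Product: 3 5-bromo-2-[(2-methylbut-3-yn-2-yl)oxy]benzaldehyde
Conditions: DBU, CuCl2·2H2O (cat.), MeCN, 0 °C to rt
Reagents that add atoms: none
Why: Copper-catalysed propargylic etherification of a phenol with a tertiary propargylic chloride, in which the copper acetylide of 2 ionises to an allenylidene-type electrophile that the acidic salicylaldehyde phenoxide captures at the tertiary carbon, a reaction that works best with electron-poor phenols such as 1.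

Step 2
Reactants: 3 5-bromo-2-[(2-methylbut-3-yn-2-yl)oxy]benzaldehyde
Product: 5 5-bromo-2-[(2-methylbut-3-yn-2-yl)oxy]phenol, via aryl formate 4 (not isolated)
Conditions: mCPBA, CH2Cl2, 0 °C to rt; then K2CO3 (cat.), MeOH, rt
Reagents that add atoms: mCPBA (3-chloroperoxybenzoic acid), O=C(OO)c1cccc(Cl)c1
Why: Baeyer–Villiger (Dakin-type) oxidation with aryl migration, favoured by the ortho alkoxy group on the migrating ring, should give formate 4, which mild methanolysis cleaves to the phenol while the terminal alkyne and the tertiary ether stay inert to the peracid.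

Step 3
Reactants: 5 5-bromo-2-[(2-methylbut-3-yn-2-yl)oxy]phenol
Product: 6 {5-bromo-2-[(2-methylbut-3-yn-2-yl)oxy]phenoxy}triisopropylsilane
Conditions: TIPSCl, imidazole, DMF, rt
Reagents that add atoms: chlorotriisopropylsilane (TIPSCl), CC(C)[Si](Cl)(C(C)C)C(C)C
Why: Standard silylation of a phenol, the triisopropylsilyl group being chosen because it should survive heat, K3PO4, DBU and the carbene step and still leave with fluoride at the end.

Step 4
Reactants: 6 {5-bromo-2-[(2-methylbut-3-yn-2-yl)oxy]phenoxy}triisopropylsilane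
Product: 7 [(6-bromo-2,2-dimethyl-2H-chromen-8-yl)oxy]triisopropylsilane
Conditions: PhNEt2, 190 °C
Reagents that add atoms: none
Why: Thermal aryl propargyl ether Claisen rearrangement to the only free ortho position, followed by enolisation, 1,5-hydrogen shift and 6π oxa-electrocyclisation of the ortho-quinone methide, builds the 2,2-dimethyl-2H-pyran ring, the gem-dimethyl group accelerating the sigmatropic shift.

Step 5
Reactants: 8 3,5-dimethoxyphenol
Product: 9 (3,5-dimethoxyphenoxy)triisopropylsilane
Conditions: TIPSCl, imidazole, DMF, rt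
Reagents that add atoms: chlorotriisopropylsilane (TIPSCl), CC(C)[Si](Cl)(C(C)C)C(C)C
Why: Standard phenol silylation that masks the acidic OH before lithiation and gives a bulky, poorly coordinating ether that will not compete as a directing group.

Step 6
Reactants: 9 (3,5-dimethoxyphenoxy)triisopropylsilane; 10 N-methoxy-N-methylacetamide
Product: 13 1-[2,6-dimethoxy-4-(triisopropylsilyloxy)phenyl]ethan-1-one, via aryllithium 11 (not isolated), via lithium hemiaminal adduct 12 (not isolated)
Conditions: n-BuLi, TMEDA, THF, 0 °C; then 10, −78 °C to 0 °C; then 1 M HCl, 0 °C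
Reagents that add atoms: none
Why: Directed ortho-metalation at the position flanked by the two methoxy groups (cooperative coordination, the silyl ether shielding its own ortho positions) followed by Weinreb amide acylation, whose chelated adduct 12 prevents over-addition until the acidic quench.

Step 7
Reactants: 13 1-[2,6-dimethoxy-4-(triisopropylsilyloxy)phenyl]ethan-1-one; 7 [(6-bromo-2,2-dimethyl-2H-chromen-8-yl)oxy]triisopropylsilane
Product: 14 1-[2,6-dimethoxy-4-(triisopropylsilyloxy)phenyl]-2-[2,2-dimethyl-8-(triisopropylsilyloxy)-2H-chromen-6-yl]ethan-1-one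
Conditions: Pd2(dba)3 (2 mol%, zerovalent palladium), Xantphos (5 mol%), K3PO4, toluene, 90 °C, slight excess of 13
Reagents that add atoms: none
Why: Palladium-catalysed α-arylation of a ketone enolate (Buchwald–Hartwig type) should form the C3–C1' bond by oxidative addition of the unhindered aryl bromide, enolate binding and reductive elimination, the methyl ketone having a single enolisable site, the product enolate being too hindered for a second arylation and K3PO4 sparing the aryl silyl ethers.

Step 8
Reactants: 14 1-[2,6-dimethoxy-4-(triisopropylsilyloxy)phenyl]-2-[2,2-dimethyl-8-(triisopropylsilyloxy)-2H-chromen-6-yl]ethan-1-one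
Product: 15 2-diazo-1-[2,6-dimethoxy-4-(triisopropylsilyloxy)phenyl]-2-[2,2-dimethyl-8-(triisopropylsilyloxy)-2H-chromen-6-yl]ethan-1-one
Conditions: p-ABSA, DBU, MeCN, 0 °C to rt
Reagents that add atoms: 4-acetamidobenzenesulfonyl azide (p-ABSA), CC(=O)Nc1ccc(cc1)S(=O)(=O)N=[N+]=[N-]
Why: Regitz diazo transfer, in which the benzylic methylene flanked by the ketone and ring B is acidic enough for DBU and its enolate attacks the terminal nitrogen of the sulfonyl azide and expels the sulfonamide.

Step 9
Reactants: 15 2-diazo-1-[2,6-dimethoxy-4-(triisopropylsilyloxy)phenyl]-2-[2,2-dimethyl-8-(triisopropylsilyloxy)-2H-chromen-6-yl]ethan-1-one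
Product: 16 (3S)-5-methoxy-7-(triisopropylsilyloxy)-3-[2,2-dimethyl-8-(triisopropylsilyloxy)-2H-chromen-6-yl]-2,3-dihydro-4H-chromen-4-one
Conditions: Rh2(PTTL)4, dirhodium tetrakis[N-phthaloyl-tert-leucinate] (1 mol%, divalent rhodium, enantiomer that gives 16 chosen by trial), CH2Cl2, 4 Å MS, 0 °C, 15 added over several hours by syringe pump at high dilution
Reagents that add atoms: none
Why: Proposed new method: the dirhodium carboxylate expels N2 from 15 to give a rhodium-bound donor–acceptor carbene at C3, which should insert into a C–H bond of an ortho methoxy group through a concerted, asynchronous three-centre transition state in which the ether oxygen stabilises the positive charge developing on the methyl carbon, so forming the C2–C3 bond. The closest known reaction type is the dirhodium-catalysed intramolecular C–H insertion of 2-alkoxyaryl diazo ketones next to the ether oxygen that gives chroman-4-ones, together with enantioselective insertion of aryl-substituted carbenes into methyl ethers; new here is the pairing of a diaryl diazo ketone with a primary O–CH3 bond. The pyranone ring closes as a six-membered ring by 1,6-insertion (carbene carbon C3 onto the methyl carbon that becomes C2), the only sp3 C–H bonds within reach being those of the two ortho methoxy groups, which interconvert by rotation about the aryl–carbonyl bond so that either insertion gives 16 and the untouched group becomes the 5-OMe. The C3 stereocentre is created at the carbene carbon under control of the chiral phthalimido-tert-leucinate ligands of the catalyst, the substrate having no other stereocentre. The step needs chemoselectivity for C–H insertion over oxonium ylide formation at the methoxy oxygen, cyclopropanation of the chromene alkene and carbene dimerisation; a methyl group migrates poorly from an oxonium ylide so that ylide formation should be reversible, the aryl donor tempers the carbene, and slow addition at high dilution keeps bimolecular paths down. The neutral conditions should leave the base-labile C3–H of 16 untouched.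

Step 10
Reactants: 16 (3S)-5-methoxy-7-(triisopropylsilyloxy)-3-[2,2-dimethyl-8-(triisopropylsilyloxy)-2H-chromen-6-yl]-2,3-dihydro-4H-chromen-4-one
Product: 17 (3S)-7-hydroxy-3-(8-hydroxy-2,2-dimethyl-2H-chromen-6-yl)-5-methoxy-2,3-dihydro-4H-chromen-4-one
Conditions: TBAF, AcOH (1:1), THF, 0 °C; pH 7 buffer work-up
Reagents that add atoms: none
Why: Fluoride-driven cleavage of both aryl silyl ethers, with acetic acid buffering the medium so that neither phenoxide nor enolate builds up and the labile C3–H (α to the ketone and benzylic) is neither epimerised nor lost by ring-opening β-elimination.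

**Compound list**

1 | 5-bromo-2-hydroxybenzaldehyde | O=Cc1cc(Br)ccc1O | starting material
2 | 3-chloro-3-methylbut-1-yne | C#CC(C)(C)Cl | starting material
3 | 5-bromo-2-[(2-methylbut-3-yn-2-yl)oxy]benzaldehyde | O=Cc1cc(Br)ccc1OC(C)(C)C#C | intermediate
4 | 5-bromo-2-[(2-methylbut-3-yn-2-yl)oxy]phenyl formate (not isolated) | O=COc1cc(Br)ccc1OC(C)(C)C#C | intermediate
5 | 5-bromo-2-[(2-methylbut-3-yn-2-yl)oxy]phenol | Oc1cc(Br)ccc1OC(C)(C)C#C | intermediate
6 | {5-bromo-2-[(2-methylbut-3-yn-2-yl)oxy]phenoxy}triisopropylsilane | CC(C)[Si](C(C)C)(C(C)C)Oc1cc(Br)ccc1OC(C)(C)C#C | intermediate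
7 | [(6-bromo-2,2-dimethyl-2H-chromen-8-yl)oxy]triisopropylsilane | CC(C)[Si](C(C)C)(C(C)C)Oc1cc(Br)cc2c1OC(C)(C)C=C2 | intermediate
8 | 3,5-dimethoxyphenol | COc1cc(O)cc(OC)c1 | starting material
9 | (3,5-dimethoxyphenoxy)triisopropylsilane | COc1cc(O[Si](C(C)C)(C(C)C)C(C)C)cc(OC)c1 | intermediate
10 | N-methoxy-N-methylacetamide | CON(C)C(C)=O | starting material
11 | [2,6-dimethoxy-4-(triisopropylsilyloxy)phenyl]lithium (not isolated) | [Li]c1c(OC)cc(O[Si](C(C)C)(C(C)C)C(C)C)cc1OC | intermediate
12 | lithium 1-[2,6-dimethoxy-4-(triisopropylsilyloxy)phenyl]-1-[methoxy(methyl)amino]ethan-1-olate (not isolated) | [Li+].[O-]C(C)(N(C)OC)c1c(OC)cc(O[Si](C(C)C)(C(C)C)C(C)C)cc1OC | intermediate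
13 | 1-[2,6-dimethoxy-4-(triisopropylsilyloxy)phenyl]ethan-1-one | CC(=O)c1c(OC)cc(O[Si](C(C)C)(C(C)C)C(C)C)cc1OC | intermediate
14 | 1-[2,6-dimethoxy-4-(triisopropylsilyloxy)phenyl]-2-[2,2-dimethyl-8-(triisopropylsilyloxy)-2H-chromen-6-yl]ethan-1-one | COc1cc(O[Si](C(C)C)(C(C)C)C(C)C)cc(OC)c1C(=O)Cc1cc(O[Si](C(C)C)(C(C)C)C(C)C)c2c(c1)C=CC(C)(C)O2 | intermediate
15 | 2-diazo-1-[2,6-dimethoxy-4-(triisopropylsilyloxy)phenyl]-2-[2,2-dimethyl-8-(triisopropylsilyloxy)-2H-chromen-6-yl]ethan-1-one | COc1cc(O[Si](C(C)C)(C(C)C)C(C)C)cc(OC)c1C(=O)C(=[N+]=[N-])c1cc(O[Si](C(C)C)(C(C)C)C(C)C)c2c(c1)C=CC(C)(C)O2 | intermediate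
16 | (3S)-5-methoxy-7-(triisopropylsilyloxy)-3-[2,2-dimethyl-8-(triisopropylsilyloxy)-2H-chromen-6-yl]-2,3-dihydro-4H-chromen-4-one | COc1cc(O[Si](C(C)C)(C(C)C)C(C)C)cc2c1C(=O)[C@@H](c1cc(O[Si](C(C)C)(C(C)C)C(C)C)c3c(c1)C=CC(C)(C)O3)CO2 | intermediate
17 | (3S)-7-hydroxy-3-(8-hydroxy-2,2-dimethyl-2H-chromen-6-yl)-5-methoxy-2,3-dihydro-4H-chromen-4-one | COc1cc(O)cc2c1C(=O)[C@@H](c1cc(O)c3c(c1)C=CC(C)(C)O3)CO2 | target

**Step count**

Total: 10 steps. Longest linear sequence: 8 steps (steps 1–4, then 7–10).

**Steps most likely to fail**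

Step 9 (proposed new method). The carbene may be diverted to an oxonium ylide at the methoxy oxygen followed by a Stevens shift, to cyclopropanation of the chromene alkene, or to dimerisation, or the insertion may proceed with poor enantioselectivity. The fallback leaves the route at deoxybenzoin 14 and rejoins it at 16 by known chemistry. BCl3 in CH2Cl2 at −78 °C, chelation-directed by the ketone, removes one of the two equivalent ortho methyl groups to give 1-[2-hydroxy-6-methoxy-4-(triisopropylsilyloxy)phenyl]-2-[2,2-dimethyl-8-(triisopropylsilyloxy)-2H-chromen-6-yl]ethan-1-one F1. Paraformaldehyde and Et2NH in warm ethanol (Mannich reaction, amine elimination, oxa-Michael closure) should convert it into racemic 5-methoxy-7-(triisopropylsilyloxy)-3-[2,2-dimethyl-8-(triisopropylsilyloxy)-2H-chromen-6-yl]-2,3-dihydro-4H-chromen-4-one F2. Because C3 of F2 epimerises under the basic conditions of transfer hydrogenation, RuCl[(S,S)-TsDPEN](p-cymene) with HCO2H/Et3N should reduce it with dynamic kinetic resolution to the cis alcohol (3S,4S)-5-methoxy-7-(triisopropylsilyloxy)-3-[2,2-dimethyl-8-(triisopropylsilyloxy)-2H-chromen-6-yl]-3,4-dihydro-2H-chromen-4-ol F3 (the antipodal ligand is used if the sense proves opposite). Dess–Martin periodinane buffered with NaHCO3 then returns the ketone as 16 without touching C3.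

Step 7. Enolate formation from the hindered ketone with the weak base may be slow, a second arylation may follow, or the silyl ethers may be lost on prolonged heating with base. The fallback leaves from bromide 7 and silyl ether 9 and rejoins at 14. Bromine–lithium exchange on 7 (n-BuLi, THF, −78 °C) and opening of ethylene oxide in the presence of BF3·OEt2 should give 2-[2,2-dimethyl-8-(triisopropylsilyloxy)-2H-chromen-6-yl]ethan-1-ol F4. Dess–Martin oxidation gives [2,2-dimethyl-8-(triisopropylsilyloxy)-2H-chromen-6-yl]acetaldehyde F5. Aryllithium 11, made from 9 as in step 6 and transmetalated with anhydrous CeCl3 to suppress enolisation, adds to F5 to give racemic 1-[2,6-dimethoxy-4-(triisopropylsilyloxy)phenyl]-2-[2,2-dimethyl-8-(triisopropylsilyloxy)-2H-chromen-6-yl]ethan-1-ol F6. A second Dess–Martin oxidation gives 14.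

Step 10. Configuration at C3 may erode through enolisation or reversible ring opening while fluoride and phenoxide are present. The fallback leaves from 16 and ends at 17, removing the acidity of C3–H before the silyl groups are cleaved. Transfer hydrogenation of 16 (RuCl[(S,S)-TsDPEN](p-cymene), HCO2H/Et3N) gives the cis alcohol (3S,4S)-5-methoxy-7-(triisopropylsilyloxy)-3-[2,2-dimethyl-8-(triisopropylsilyloxy)-2H-chromen-6-yl]-3,4-dihydro-2H-chromen-4-ol F3, the same compound as in the fallback to step 9. TBAF in THF then frees both phenols to give (3S,4S)-3-(8-hydroxy-2,2-dimethyl-2H-chromen-6-yl)-5-methoxy-3,4-dihydro-2H-chromene-4,7-diol F7. DDQ (one equivalent) in dioxane at room temperature should oxidise the para-hydroxybenzylic C4 carbinol back to the ketone through the quinone methide, giving 17 under non-basic conditions.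

**Further compounds**

F1 | step 9 | 1-[2-hydroxy-6-methoxy-4-(triisopropylsilyloxy)phenyl]-2-[2,2-dimethyl-8-(triisopropylsilyloxy)-2H-chromen-6-yl]ethan-1-one | COc1cc(O[Si](C(C)C)(C(C)C)C(C)C)cc(O)c1C(=O)Cc1cc(O[Si](C(C)C)(C(C)C)C(C)C)c2c(c1)C=CC(C)(C)O2
F2 | step 9 | racemic 5-methoxy-7-(triisopropylsilyloxy)-3-[2,2-dimethyl-8-(triisopropylsilyloxy)-2H-chromen-6-yl]-2,3-dihydro-4H-chromen-4-one | COc1cc(O[Si](C(C)C)(C(C)C)C(C)C)cc2c1C(=O)C(c1cc(O[Si](C(C)C)(C(C)C)C(C)C)c3c(c1)C=CC(C)(C)O3)CO2
F3 | step 9 | (3S,4S)-5-methoxy-7-(triisopropylsilyloxy)-3-[2,2-dimethyl-8-(triisopropylsilyloxy)-2H-chromen-6-yl]-3,4-dihydro-2H-chromen-4-ol | COc1cc(O[Si](C(C)C)(C(C)C)C(C)C)cc2c1[C@@H](O)[C@@H](c1cc(O[Si](C(C)C)(C(C)C)C(C)C)c3c(c1)C=CC(C)(C)O3)CO2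
F4 | step 7 | 2-[2,2-dimethyl-8-(triisopropylsilyloxy)-2H-chromen-6-yl]ethan-1-ol | OCCc1cc(O[Si](C(C)C)(C(C)C)C(C)C)c2c(c1)C=CC(C)(C)O2
F5 | step 7 | [2,2-dimethyl-8-(triisopropylsilyloxy)-2H-chromen-6-yl]acetaldehyde | O=CCc1cc(O[Si](C(C)C)(C(C)C)C(C)C)c2c(c1)C=CC(C)(C)O2
F6 | step 7 | racemic 1-[2,6-dimethoxy-4-(triisopropylsilyloxy)phenyl]-2-[2,2-dimethyl-8-(triisopropylsilyloxy)-2H-chromen-6-yl]ethan-1-ol | COc1cc(O[Si](C(C)C)(C(C)C)C(C)C)cc(OC)c1C(O)Cc1cc(O[Si](C(C)C)(C(C)C)C(C)C)c2c(c1)C=CC(C)(C)O2
F7 | step 10 | (3S,4S)-3-(8-hydroxy-2,2-dimethyl-2H-chromen-6-yl)-5-methoxy-3,4-dihydro-2H-chromene-4,7-diol | COc1cc(O)cc2c1[C@@H](O)[C@@H](c1cc(O)c3c(c1)C=CC(C)(C)O3)CO2
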